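**Retrosynthetic overview**
- The target comes from a 3-O-TBS-protected 8-hydroxy macrolactone by Yamaguchi acylation of C8–OH with a (Z)-4-silyloxy-2-methylbut-2-enoic acid (from 3-methylfuran-2(5H)-one), then desilylation.
- The ten-membered carbocycle and the cis-fused α-methylene lactone form in one operation by closing C6–C7. A CrCl2-generated 2-(methoxycarbonyl)allyl nucleophile (C7, the β-carbon of an enoate, made a donor: an ester homoenolate equivalent) adds to the C6 Z-enal, and the C6 alkoxide lactonises.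
- The acyclic precursor comes from a Morita–Baylis–Hillman reaction and allylic bromination at a C7 aldehyde, a Z-selective Wittig reaction at a C4 methyl ketone, and a Shi epoxidation of the Z-C1=C10 olefin.
- The C1–C2 bond comes from a Z-alkenyl metal and methyl (S)-glycidate (C3); the Z-iodoalkene comes from anti-carboalumination of (R)-pent-4-yne-1,2-diol, made from (S)-glycidol and acetylide (C8).
- Ring order: the epoxide first (step 6), then the macrocycle and lactone together (step 12).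

Assumption: the SMILES is taken literally – (1R,3S,6S,7R,8R,10S), lactone cis-fused (H6/H7 syn), 1,10-epoxide cis (C2 and C9 on the same side), 4Z ring olefin, Z side-chain enoate; germacrane locants (C1–C15) are used for all intermediates.

**Route**

Step 1
Reactants: 1 (S)-glycidol; 2 lithium acetylide–ethylenediamine complex
Product: 3 (2R)-pent-4-yne-1,2-diol
Conditions: 2 (2.5 equiv), DMSO, 0 °C → rt; aq. NH4Cl
Reagents that add atoms: none
Why: SN2 alkynylation at the unsubstituted epoxide carbon (C9) leaves the glycidol stereocentre untouched, so C8 is delivered as (R).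

Step 2
Reactants: 3 (2R)-pent-4-yne-1,2-diol
Product: 6 (2R,4Z)-5-iodo-4-methylpent-4-ene-1,2-diol, via E-alkenylalane 4 (not isolated), via Z-alkenylalane 5 (not isolated)
Conditions: Me3Al (4 equiv), (C5H5)2ZrCl2 (25 mol %), ClCH2CH2Cl, 0 °C → rt; then AlCl3 (10 mol %), 50 °C; then I2, THF, −30 → 0 °C; aq. Na2S2O3, aq. KNaC4H4O6
Reagents that add atoms: trimethylaluminium, C[Al](C)C; iodine, II
Why: Negishi zirconium-catalysed methylalumination puts CH3 on C10 and Al on C1 syn, chelation by the homopropargylic aluminium alkoxide on heating isomerises the alkenylalane to the Z isomer (anti-carbometalation), and iodinolysis with retention fixes the C1=C10 geometry (C2 and C9 cis).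

Step 3
Reactants: 6 (2R,4Z)-5-iodo-4-methylpent-4-ene-1,2-diol
Product: 7 (2R,4Z)-5-iodo-4-methyl-1,2-bis(triethylsilyloxy)pent-4-ene
Conditions: Et3SiCl (2.4 equiv), imidazole, DMF, 0 °C → rt
Reagents that add atoms: chlorotriethylsilane, CC[Si](Cl)(CC)CC
Why: Silyl ether formation on both hydroxyls gives a primary TES ether that is later oxidised directly to the C7 aldehyde and a secondary TES ether that serves as the temporary C8 protecting group.

Step 4
Reactants: 7 (2R,4Z)-5-iodo-4-methyl-1,2-bis(triethylsilyloxy)pent-4-ene; 8 methyl (S)-glycidate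
Product: 11 methyl (2S,4Z,7R)-2-hydroxy-5-methyl-7,8-bis(triethylsilyloxy)oct-4-enoate, via alkenyllithium 9 (not isolated), via alkenylmagnesium bromide 10 (not isolated)
Conditions: t-BuLi (2.0 equiv), Et2O, −78 °C; MgBr2·OEt2, −78 → −40 °C; CuBr·SMe2 (10 mol %), 8 (1.2 equiv), THF, −40 → −10 °C; aq. NH4Cl
Reagents that add atoms: none
Why: Iodine–lithium exchange with retention of the Z geometry, transmetalation and copper-catalysed SN2 opening of the glycidic ester at its CH2 carbon form the C1–C2 bond and carry the (S) centre of 8 over unchanged as C3.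

Step 5
Reactants: 11 methyl (2S,4Z,7R)-2-hydroxy-5-methyl-7,8-bis(triethylsilyloxy)oct-4-enoate
Product: 12 methyl (2S,4Z,7R)-2-(tert-butyldimethylsilyloxy)-5-methyl-7,8-bis(triethylsilyloxy)oct-4-enoate
Conditions: TBSCl, imidazole, DMAP (cat.), DMF, rt
Reagents that add atoms: tert-butyldimethylsilyl chloride, CC(C)(C)[Si](C)(C)Cl
Why: Silyl ether formation masks C3–OH with a group that outlasts the TES ethers, which prevents later furan or lactol formation with the C6 carbonyl and allows selective release of C8–OH.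

Step 6
Reactants: 12 methyl (2S,4Z,7R)-2-(tert-butyldimethylsilyloxy)-5-methyl-7,8-bis(triethylsilyloxy)oct-4-enoate
Product: 13 methyl (2S)-2-(tert-butyldimethylsilyloxy)-3-[(2R,3S)-3-[(2R)-2,3-bis(triethylsilyloxy)propyl]-3-methyloxiran-2-yl]propanoate
Conditions: D-fructose-derived Shi ketone (30 mol %), KHSO5 (as 2KHSO5·KHSO4·K2SO4), K2CO3, Bu4NHSO4, MeCN/CH2(OMe)2/aq. Na2B4O7 buffer (pH 10.5), 0 °C
Reagents that add atoms: potassium peroxymonosulfate, [K+].[O-]S(=O)(=O)OO
Why: In the Shi asymmetric epoxidation the chiral dioxirane attacks the only olefin through a spiro transition state whose face is fixed by the single vinylic hydrogen, giving C1 (R) and, stereospecifically from the Z-olefin, C10 (S) as the cis-epoxide.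

Step 7
Reactants: 13 methyl (2S)-2-(tert-butyldimethylsilyloxy)-3-[(2R,3S)-3-[(2R)-2,3-bis(triethylsilyloxy)propyl]-3-methyloxiran-2-yl]propanoate
Product: 15 (3S)-3-(tert-butyldimethylsilyloxy)-4-[(2R,3S)-3-[(2R)-2,3-bis(triethylsilyloxy)propyl]-3-methyloxiran-2-yl]butan-2-one, via Weinreb amide 14 (not isolated)
Conditions: MeNH(OMe)·HCl, i-PrMgCl, THF, −20 °C; then MeMgBr, −20 → 0 °C; aq. NH4Cl
Reagents that add atoms: methylmagnesium bromide, C[Mg]Br
Why: In this Weinreb ketone synthesis the magnesium amide converts the ester into the N-methoxy-N-methyl amide, whose chelated tetrahedral adduct with MeMgBr collapses only on work-up, so the C4 methyl ketone (C15 introduced) forms without over-addition or epimerisation of C3.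

Step 8
Reactants: 15 (3S)-3-(tert-butyldimethylsilyloxy)-4-[(2R,3S)-3-[(2R)-2,3-bis(triethylsilyloxy)propyl]-3-methyloxiran-2-yl]butan-2-one; 16 (2-hydroxyethyl)triphenylphosphonium bromide
Product: 18 (2Z,4S)-4-(tert-butyldimethylsilyloxy)-5-[(2R,3S)-3-[(2R)-2,3-bis(triethylsilyloxy)propyl]-3-methyloxiran-2-yl]-3-methylpent-2-en-1-ol, via oxido ylide 17 (not isolated)
Conditions: 16 (2.5 equiv), n-BuLi (5 equiv), THF, −78 → 0 °C; then 15, −78 °C → rt; aq. NH4Cl
Reagents that add atoms: none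
Why: Wittig olefination of an α-alkoxy ketone with an unstabilised ylide places the alkoxy-bearing carbon (C3) cis to the ylide substituent (C6), as in Still's Z-selective synthesis of trisubstituted allylic alcohols, giving the 4Z olefin with C6–OH already free.

Step 9
Reactants: 18 (2Z,4S)-4-(tert-butyldimethylsilyloxy)-5-[(2R,3S)-3-[(2R)-2,3-bis(triethylsilyloxy)propyl]-3-methyloxiran-2-yl]-3-methylpent-2-en-1-ol
Product: 19 (2Z,4S)-4-(tert-butyldimethylsilyloxy)-3-methyl-5-[(2R,3S)-3-methyl-3-[(2R)-3-oxo-2-(triethylsilyloxy)propyl]oxiran-2-yl]pent-2-enal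
Conditions: (COCl)2, DMSO, CH2Cl2, −78 → −30 °C; then Et3N, −78 → 0 °C
Reagents that add atoms: none
Why: Swern oxidation converts the allylic alcohol into the Z-enal and, as is known for primary triethylsilyl ethers under these conditions, cleaves and oxidises the primary TES ether to the C7 aldehyde in the same operation, while the secondary TES and TBS ethers survive.

Step 10
Reactants: 19 (2Z,4S)-4-(tert-butyldimethylsilyloxy)-3-methyl-5-[(2R,3S)-3-methyl-3-[(2R)-3-oxo-2-(triethylsilyloxy)propyl]oxiran-2-yl]pent-2-enal; 20 methyl acrylate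
Product: 21 methyl (4R)-3-hydroxy-2-methylidene-5-[(2S,3R)-2-methyl-3-[(2S,3Z)-2-(tert-butyldimethylsilyloxy)-3-methyl-5-oxopent-3-en-1-yl]oxiran-2-yl]-4-(triethylsilyloxy)pentanoate (both C3 epimers)
Conditions: 20 (10 equiv), DABCO (1 equiv), MeOH (cat.), rt
Reagents that add atoms: none
Why: In the Morita–Baylis–Hillman reaction the ammonium enolate of the acrylate adds only to the activated α-silyloxy aldehyde (the β,β-disubstituted enal is inert), and the new C7 carbinol centre is irrelevant because it becomes sp2 in step 11.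

Step 11
Reactants: 21 methyl (4R)-3-hydroxy-2-methylidene-5-[(2S,3R)-2-methyl-3-[(2S,3Z)-2-(tert-butyldimethylsilyloxy)-3-methyl-5-oxopent-3-en-1-yl]oxiran-2-yl]-4-(triethylsilyloxy)pentanoate
Product: 22 methyl (2Z,4R)-2-(bromomethyl)-5-[(2S,3R)-2-methyl-3-[(2S,3Z)-2-(tert-butyldimethylsilyloxy)-3-methyl-5-oxopent-3-en-1-yl]oxiran-2-yl]-4-(triethylsilyloxy)pent-2-enoate
Conditions: NBS, Me2S, CH2Cl2, 0 °C → rt
Reagents that add atoms: N-bromosuccinimide, O=C1CCC(=O)N1Br
Why: Corey–Kim-type activation of the allylic alcohol and SN2′ attack of bromide (allylic transposition) give the thermodynamically preferred Z-2-(bromomethyl)enoate under neutral conditions that spare enal, epoxide and silyl ethers.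

Step 12
Reactants: 22 methyl (2Z,4R)-2-(bromomethyl)-5-[(2S,3R)-2-methyl-3-[(2S,3Z)-2-(tert-butyldimethylsilyloxy)-3-methyl-5-oxopent-3-en-1-yl]oxiran-2-yl]-4-(triethylsilyloxy)pent-2-enoate
Product: 25 (1R,3S,6S,7S,8R,10S)-3-(tert-butyldimethylsilyloxy)-1,10-epoxy-8-(triethylsilyloxy)germacra-4(Z),11(13)-dien-12,6-olide, via allylchromium species 23 (not isolated), via chromium alkoxide 24 (not isolated)
Conditions: CrCl2 (8 equiv), THF/DMF 4:1, rt, addition of 22 over 12 h (final 0.002 M); aq. NH4Cl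
Reagents that add atoms: none
Why: In this intramolecular Nozaki–Hiyama-type Barbier allylation CrCl2 converts the natively electrophilic β-carbon of the enoate (C7) into a donor (an ester homoenolate equivalent) that adds through its γ-position to the equally electrophilic C6 aldehyde carbon; the chair transition state of the Z-allyl unit with the enal chain equatorial gives the syn adduct (cis-fused lactone, C6), bond formation anti to the C8–C9 bond with C8–H eclipsing the allyl plane is expected to set C7, and the C6 alkoxide lactonises onto the ester.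

Step 13
Reactants: 25 (1R,3S,6S,7S,8R,10S)-3-(tert-butyldimethylsilyloxy)-1,10-epoxy-8-(triethylsilyloxy)germacra-4(Z),11(13)-dien-12,6-olide
Product: 26 (1R,3S,6S,7R,8R,10S)-3-(tert-butyldimethylsilyloxy)-1,10-epoxy-8-hydroxygermacra-4(Z),11(13)-dien-12,6-olide
Conditions: HF·pyridine, pyridine, THF, 0 °C
Reagents that add atoms: none
Why: Selective desilylation works because the secondary TES ether is cleaved far faster than the TBS ether by buffered HF·pyridine, which also spares the epoxide and the α-methylene lactone.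

Step 14
Reactants: 27 3-methylfuran-2(5H)-one
Product: 30 (Z)-4-(tert-butyldimethylsilyloxy)-2-methylbut-2-enoic acid, via potassium hydroxy-enoate 28 (not isolated), via bis-silyl derivative 29 (not isolated)
Conditions: KOH (1.05 equiv), MeOH/H2O, 0 °C → rt, evaporate; TBSCl, imidazole, DMF, rt; K2CO3, MeOH/THF/H2O, then pH 5
Reagents that add atoms: potassium hydroxide, [K+].[OH-]; tert-butyldimethylsilyl chloride, CC(C)(C)[Si](C)(C)Cl
Why: Saponification of the butenolide releases the hydroxy acid with the Z geometry fixed by the ring, and exhaustive silylation followed by selective hydrolysis of the labile silyl ester gives the O-protected acid without relactonisation.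

Step 15
Reactants: 26 (1R,3S,6S,7R,8R,10S)-3-(tert-butyldimethylsilyloxy)-1,10-epoxy-8-hydroxygermacra-4(Z),11(13)-dien-12,6-olide; 30 (Z)-4-(tert-butyldimethylsilyloxy)-2-methylbut-2-enoic acid
Product: 32 (1R,3S,6S,7R,8R,10S)-3-(tert-butyldimethylsilyloxy)-8-[(Z)-4-(tert-butyldimethylsilyloxy)-2-methylbut-2-enoyloxy]-1,10-epoxygermacra-4(Z),11(13)-dien-12,6-olide, via mixed anhydride 31 (not isolated)
Conditions: 2,4,6-Cl3C6H2COCl, Et3N, toluene, rt; then 26, DMAP, toluene, rt → 40 °C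
Reagents that add atoms: none
Why: Yamaguchi esterification through the mixed anhydride acylates the hindered C8 hydroxyl under conditions known to keep angelate-type Z-enoates from isomerising.

Step 16
Reactants: 32 (1R,3S,6S,7R,8R,10S)-3-(tert-butyldimethylsilyloxy)-8-[(Z)-4-(tert-butyldimethylsilyloxy)-2-methylbut-2-enoyloxy]-1,10-epoxygermacra-4(Z),11(13)-dien-12,6-olide
Product: 33 (1R,3S,6S,7R,8R,10S)-1,10-epoxy-3-hydroxy-8-[(Z)-4-hydroxy-2-methylbut-2-enoyloxy]germacra-4(Z),11(13)-dien-12,6-olide (CNP0410854.1)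
Conditions: HF·pyridine, pyridine, THF, 0 °C → rt
Reagents that add atoms: none
Why: Global desilylation with buffered fluoride removes both TBS ethers under non-basic conditions, so the freed Z-γ-hydroxy enoate does not lactonise and the epoxide and α-methylene lactone stay intact.

**Compound list**

1 | (S)-glycidol | OC[C@H]1CO1 | starting material
2 | lithium acetylide–ethylenediamine complex | [Li]C#C.NCCN | starting material
3 | (2R)-pent-4-yne-1,2-diol | C#CC[C@@H](O)CO | intermediate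
4 | dimethyl[(1E,4R)-4,5-bis(dimethylaluminooxy)-2-methylpent-1-en-1-yl]aluminium (syn adduct, drawn as monomer) | C[Al](C)/C=C(\C)C[C@@H](O[Al](C)C)CO[Al](C)C | intermediate
5 | dimethyl[(1Z,4R)-4,5-bis(dimethylaluminooxy)-2-methylpent-1-en-1-yl]aluminium (oxygen-chelated, drawn as monomer) | C[Al](C)/C=C(/C)C[C@@H](O[Al](C)C)CO[Al](C)C | intermediate
6 | (2R,4Z)-5-iodo-4-methylpent-4-ene-1,2-diol | I/C=C(/C)C[C@@H](O)CO | intermediate
7 | (2R,4Z)-5-iodo-4-methyl-1,2-bis(triethylsilyloxy)pent-4-ene | I/C=C(/C)C[C@@H](O[Si](CC)(CC)CC)CO[Si](CC)(CC)CC | intermediate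
8 | methyl (S)-glycidate [methyl (2S)-oxirane-2-carboxylate] | COC(=O)[C@@H]1CO1 | starting material
9 | (1Z,4R)-[2-methyl-4,5-bis(triethylsilyloxy)pent-1-en-1-yl]lithium | [Li]/C=C(/C)C[C@@H](O[Si](CC)(CC)CC)CO[Si](CC)(CC)CC | intermediate
10 | (1Z,4R)-[2-methyl-4,5-bis(triethylsilyloxy)pent-1-en-1-yl]magnesium bromide | Br[Mg]/C=C(/C)C[C@@H](O[Si](CC)(CC)CC)CO[Si](CC)(CC)CC | intermediate
11 | methyl (2S,4Z,7R)-2-hydroxy-5-methyl-7,8-bis(triethylsilyloxy)oct-4-enoate | COC(=O)[C@@H](O)C/C=C(/C)C[C@@H](O[Si](CC)(CC)CC)CO[Si](CC)(CC)CC | intermediate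
12 | methyl (2S,4Z,7R)-2-(tert-butyldimethylsilyloxy)-5-methyl-7,8-bis(triethylsilyloxy)oct-4-enoate | COC(=O)[C@@H](O[Si](C)(C)C(C)(C)C)C/C=C(/C)C[C@@H](O[Si](CC)(CC)CC)CO[Si](CC)(CC)CC | intermediate
13 | methyl (2S)-2-(tert-butyldimethylsilyloxy)-3-[(2R,3S)-3-[(2R)-2,3-bis(triethylsilyloxy)propyl]-3-methyloxiran-2-yl]propanoate | COC(=O)[C@@H](O[Si](C)(C)C(C)(C)C)C[C@H]1O[C@@]1(C)C[C@@H](O[Si](CC)(CC)CC)CO[Si](CC)(CC)CC | intermediate
14 | (2S)-2-(tert-butyldimethylsilyloxy)-3-[(2R,3S)-3-[(2R)-2,3-bis(triethylsilyloxy)propyl]-3-methyloxiran-2-yl]-N-methoxy-N-methylpropanamide | CON(C)C(=O)[C@@H](O[Si](C)(C)C(C)(C)C)C[C@H]1O[C@@]1(C)C[C@@H](O[Si](CC)(CC)CC)CO[Si](CC)(CC)CC | intermediate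
15 | (3S)-3-(tert-butyldimethylsilyloxy)-4-[(2R,3S)-3-[(2R)-2,3-bis(triethylsilyloxy)propyl]-3-methyloxiran-2-yl]butan-2-one | CC(=O)[C@@H](O[Si](C)(C)C(C)(C)C)C[C@H]1O[C@@]1(C)C[C@@H](O[Si](CC)(CC)CC)CO[Si](CC)(CC)CC | intermediate
16 | (2-hydroxyethyl)triphenylphosphonium bromide | OCC[P+](c1ccccc1)(c1ccccc1)c1ccccc1.[Br-] | starting material
17 | lithium 2-(triphenylphosphoranylidene)ethanolate | [Li]OCC=P(c1ccccc1)(c1ccccc1)c1ccccc1 | intermediate
18 | (2Z,4S)-4-(tert-butyldimethylsilyloxy)-5-[(2R,3S)-3-[(2R)-2,3-bis(triethylsilyloxy)propyl]-3-methyloxiran-2-yl]-3-methylpent-2-en-1-ol | OC/C=C(/C)[C@@H](O[Si](C)(C)C(C)(C)C)C[C@H]1O[C@@]1(C)C[C@@H](O[Si](CC)(CC)CC)CO[Si](CC)(CC)CC | intermediate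
19 | (2Z,4S)-4-(tert-butyldimethylsilyloxy)-3-methyl-5-[(2R,3S)-3-methyl-3-[(2R)-3-oxo-2-(triethylsilyloxy)propyl]oxiran-2-yl]pent-2-enal | O=C/C=C(/C)[C@@H](O[Si](C)(C)C(C)(C)C)C[C@H]1O[C@@]1(C)C[C@@H](O[Si](CC)(CC)CC)C=O | intermediate
20 | methyl acrylate | C=CC(=O)OC | starting material
21 | methyl (4R)-3-hydroxy-2-methylidene-5-[(2S,3R)-2-methyl-3-[(2S,3Z)-2-(tert-butyldimethylsilyloxy)-3-methyl-5-oxopent-3-en-1-yl]oxiran-2-yl]-4-(triethylsilyloxy)pentanoate (C3 epimers) | O=C/C=C(/C)[C@@H](O[Si](C)(C)C(C)(C)C)C[C@H]1O[C@@]1(C)C[C@@H](O[Si](CC)(CC)CC)C(O)C(=C)C(=O)OC | intermediate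
22 | methyl (2Z,4R)-2-(bromomethyl)-5-[(2S,3R)-2-methyl-3-[(2S,3Z)-2-(tert-butyldimethylsilyloxy)-3-methyl-5-oxopent-3-en-1-yl]oxiran-2-yl]-4-(triethylsilyloxy)pent-2-enoate | O=C/C=C(/C)[C@@H](O[Si](C)(C)C(C)(C)C)C[C@H]1O[C@@]1(C)C[C@@H](O[Si](CC)(CC)CC)/C=C(\CBr)C(=O)OC | intermediate
23 | allylchromium dichloride from 22 (CrCl2 in place of Br at C13) | O=C/C=C(/C)[C@@H](O[Si](C)(C)C(C)(C)C)C[C@H]1O[C@@]1(C)C[C@@H](O[Si](CC)(CC)CC)/C=C(\C[Cr](Cl)Cl)C(=O)OC | intermediate
24 | ring-closed C6 chromium alkoxide, methyl ester not yet lactonised | COC(=O)C(=C)[C@H]1[C@@H](O[Cr](Cl)Cl)/C=C(/C)[C@@H](O[Si](C)(C)C(C)(C)C)C[C@H]2O[C@@]2(C)C[C@H]1O[Si](CC)(CC)CC | intermediate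
25 | (1R,3S,6S,7S,8R,10S)-3-(tert-butyldimethylsilyloxy)-1,10-epoxy-8-(triethylsilyloxy)germacra-4(Z),11(13)-dien-12,6-olide | C=C1C(=O)O[C@H]2/C=C(/C)[C@@H](O[Si](C)(C)C(C)(C)C)C[C@H]3O[C@@]3(C)C[C@@H](O[Si](CC)(CC)CC)[C@@H]12 | intermediate
26 | (1R,3S,6S,7R,8R,10S)-3-(tert-butyldimethylsilyloxy)-1,10-epoxy-8-hydroxygermacra-4(Z),11(13)-dien-12,6-olide | C=C1C(=O)O[C@H]2/C=C(/C)[C@@H](O[Si](C)(C)C(C)(C)C)C[C@H]3O[C@@]3(C)C[C@@H](O)[C@@H]12 | intermediate
27 | 3-methylfuran-2(5H)-one | CC1=CCOC1=O | starting material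
28 | potassium (Z)-4-hydroxy-2-methylbut-2-enoate | [K+].[O-]C(=O)/C(C)=C\CO | intermediate
29 | tert-butyldimethylsilyl (Z)-4-(tert-butyldimethylsilyloxy)-2-methylbut-2-enoate | CC(C)(C)[Si](C)(C)OC(=O)/C(C)=C\CO[Si](C)(C)C(C)(C)C | intermediate
30 | (Z)-4-(tert-butyldimethylsilyloxy)-2-methylbut-2-enoic acid | OC(=O)/C(C)=C\CO[Si](C)(C)C(C)(C)C | intermediate
31 | (Z)-4-(tert-butyldimethylsilyloxy)-2-methylbut-2-enoic 2,4,6-trichlorobenzoic anhydride | O=C(OC(=O)/C(C)=C\CO[Si](C)(C)C(C)(C)C)c1c(Cl)cc(Cl)cc1Cl | intermediate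
32 | (1R,3S,6S,7R,8R,10S)-3-(tert-butyldimethylsilyloxy)-8-[(Z)-4-(tert-butyldimethylsilyloxy)-2-methylbut-2-enoyloxy]-1,10-epoxygermacra-4(Z),11(13)-dien-12,6-olide | C=C1C(=O)O[C@H]2/C=C(/C)[C@@H](O[Si](C)(C)C(C)(C)C)C[C@H]3O[C@@]3(C)C[C@@H](OC(=O)/C(C)=C\CO[Si](C)(C)C(C)(C)C)[C@@H]12 | intermediate
33 | (1R,3S,6S,7R,8R,10S)-1,10-epoxy-3-hydroxy-8-[(Z)-4-hydroxy-2-methylbut-2-enoyloxy]germacra-4(Z),11(13)-dien-12,6-olide | C=C1C(=O)O[C@H]2/C=C(/C)[C@@H](O)C[C@H]3O[C@@]3(C)C[C@@H](OC(=O)/C(C)=C\CO)[C@@H]12 | target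

**Step count and risks**

Total step count: 16. Longest linear sequence: 15 steps (steps 1–13, 15 and 16, from (S)-glycidol); step 14 makes the side-chain acid.

The three steps most likely to fail:

Step 12 (macrocyclisation). The risks are reductive dimerisation and, above all, the facial selectivity at C7, which rests on a conformational model and not on direct precedent for this ring. The fallback sets out from bromide 22 and comes back at 25. Compound 22 is borylated (B2pin2, Pd2(dba)3 [tris(dibenzylideneacetone)dipalladium], KOAc, toluene, 50 °C) to the isolable methyl 2-[(pinacolatoboryl)methyl]enoate F1, a bench-stable form of the same homoenolate equivalent. F1 is cyclised without any metal reductant by heating at high dilution (toluene, 0.002 M, 90 °C). The closed six-membered allylboration transition state is tighter than the chromium one, and the borate alkoxide lactonises to 25.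

Step 8 (Wittig olefination). The oxido ylide may erode the Z preference of the α-alkoxy ketone or epimerise C3 by enolisation. The fallback sets out from the Weinreb amide 14, which is isolated instead of being treated with MeMgBr, and comes back at 18. i-Bu2AlH (THF, −78 °C) reduces 14 to the α-silyloxy aldehyde F2. Dimethyl (1-diazo-2-oxopropyl)phosphonate with K2CO3 in MeOH gives the terminal alkyne F3. n-BuLi followed by ClCO2Me gives the ynoate F4. Me2CuLi (THF, −78 °C) adds syn to give the Z-β-methyl enoate F5, with methyl and H5 cis and therefore C3 and C6 cis. i-Bu2AlH (CH2Cl2, −78 °C) reduces the ester to 18.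

Step 10 (Morita–Baylis–Hillman reaction on the dialdehyde). The long exposure to the amine may isomerise the Z-enal, epimerise C8 or move the C8 silyl group. The fallback sets out from 19 and comes back at 21. Methyl propiolate is hydroaluminated (i-Bu2AlH, N-methylmorpholine N-oxide, THF, 0 °C) to [1-(methoxycarbonyl)ethenyl]diisobutylaluminium F6, a preformed α-acrylate anion equivalent. F6 (1.1 equiv, −78 °C) is added to 19, where it attacks the more electrophilic α-silyloxy aldehyde within minutes and without any amine, giving 21.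

Further compounds
F1 | step 12 | methyl (2E,4R)-5-[(2S,3R)-2-methyl-3-[(2S,3Z)-2-(tert-butyldimethylsilyloxy)-3-methyl-5-oxopent-3-en-1-yl]oxiran-2-yl]-2-[(4,4,5,5-tetramethyl-1,3,2-dioxaborolan-2-yl)methyl]-4-(triethylsilyloxy)pent-2-enoate | O=C/C=C(/C)[C@@H](O[Si](C)(C)C(C)(C)C)C[C@H]1O[C@@]1(C)C[C@@H](O[Si](CC)(CC)CC)/C=C(\CB1OC(C)(C)C(C)(C)O1)C(=O)OC
F2 | step 8 | (2S)-2-(tert-butyldimethylsilyloxy)-3-[(2R,3S)-3-[(2R)-2,3-bis(triethylsilyloxy)propyl]-3-methyloxiran-2-yl]propanal | O=C[C@@H](O[Si](C)(C)C(C)(C)C)C[C@H]1O[C@@]1(C)C[C@@H](O[Si](CC)(CC)CC)CO[Si](CC)(CC)CC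
F3 | step 8 | (3S)-3-(tert-butyldimethylsilyloxy)-4-[(2R,3S)-3-[(2R)-2,3-bis(triethylsilyloxy)propyl]-3-methyloxiran-2-yl]but-1-yne | C#C[C@@H](O[Si](C)(C)C(C)(C)C)C[C@H]1O[C@@]1(C)C[C@@H](O[Si](CC)(CC)CC)CO[Si](CC)(CC)CC
F4 | step 8 | methyl (4S)-4-(tert-butyldimethylsilyloxy)-5-[(2R,3S)-3-[(2R)-2,3-bis(triethylsilyloxy)propyl]-3-methyloxiran-2-yl]pent-2-ynoate | COC(=O)C#C[C@@H](O[Si](C)(C)C(C)(C)C)C[C@H]1O[C@@]1(C)C[C@@H](O[Si](CC)(CC)CC)CO[Si](CC)(CC)CC
F5 | step 8 | methyl (2Z,4S)-4-(tert-butyldimethylsilyloxy)-5-[(2R,3S)-3-[(2R)-2,3-bis(triethylsilyloxy)propyl]-3-methyloxiran-2-yl]-3-methylpent-2-enoate | COC(=O)/C=C(/C)[C@@H](O[Si](C)(C)C(C)(C)C)C[C@H]1O[C@@]1(C)C[C@@H](O[Si](CC)(CC)CC)CO[Si](CC)(CC)CC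
F6 | step 10 | [1-(methoxycarbonyl)ethenyl]bis(2-methylpropyl)aluminium | C=C(C(=O)OC)[Al](CC(C)C)CC(C)C
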